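## Analysis of the target

Target 14 is 4,4'-(ethane-1,2-diyl)bis(3,5,6-tribromobenzene-1,2-diol): two identical, fully substituted benzene rings joined by a CH2–CH2 bridge. It has no other ring and no stereocentre, so the two halves are related by symmetry alone. Each ring is numbered C1 (bridge CH2), C2 (Br), C3 (OH), C4 (OH), C5 (Br), C6 (Br). The sensitive groups are the two catechols, which are oxidised to ortho-quinones by the electrophiles needed for bromination; the six aryl C–Br bonds, which exclude reducing conditions, organolithium reagents and hydrogenation catalysts; and the benzylic CH2 groups, which can be brominated by radical chains. The difficulty is positional: six bromine and four oxygen atoms must be placed on two rings without isomers, ideally with each operation done on both halves in one flask. The plan rests on the fact that C2–C3–C4 of each ring matches the ester carbon, ketone carbon and methoxylated carbon of the 4-methoxyacetoacetate 1, while C5–C6–C1 is a three-carbon unit with C5 at the aldehyde level and C1 at the ketone level, the two C1 atoms being the carbonyl carbons of a succinyl unit. An ester at C2, ortho to the C3 hydroxyl, can later be displaced by electrophilic bromine with loss of the carboxyl carbon, so the ring synthesis leaves hydrogen only where bromine must go.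

## Retrosynthetic reasoning

**14 from 13.** The last bonds cut are the two O–CH3 bonds at C4. One oxygen of each catechol stays masked to the end because a free catechol would be oxidised during bromination, whereas mono-ether 13 still has one free hydroxyl per ring to drive that bromination. The forward step only has to cleave two aryl methyl ethers without touching six C–Br bonds.

**13 from 12.** All six C–Br bonds are cut together: four go back to C–H (C5, C6) and two to C–CO2H (C2). In 12 the positions C1, C3 and C4 are occupied and C2 carries a carboxyl ortho to the free hydroxyl, so bromine has exactly three places per ring to go and no isomer can form. The ring synthesis therefore need not deliver any halogen. The forward reaction must achieve two ordinary substitutions and one ipso-substitution with loss of the carboxyl carbon per ring.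

**12 from 11.** The carboxyl group can only leave in the ipso step if it is free, so diacid 12 is traced to diester 11 by hydrolysis. Nothing else changes.

**11 from 9 and 3.** In each ring the bonds C4–C5 and C1–C2 are cut. Only this pair of cuts divides the ring into a C2–C3–C4 fragment that carries the ester and both oxygens in a 1,3-dicarbonyl relationship, and a C5–C6–C1 fragment with ends at the aldehyde and ketone levels. Because the bridge joins the two ketone carbons, one eight-carbon chain, 9, is the electrophilic half of both rings and two molecules of 3 are the nucleophilic halves. Four skeletal bonds and both rings are gained in one operation, with every substituent placed by connectivity. The forward reaction must join the diene terminus to the acetal carbon and the ester-bearing carbon to the ketone carbon, not the reverse, at both ends of 9, and then aromatise. It is planned to pass through open-chain intermediate 10 so that this orientation is fixed before the rings close.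

**3 from 2 and 1.** The two O–Si bonds of 3 are cut in turn, through mono-silyl enol ether 2 back to keto ester 1, which already holds C2, C3 and C4 with their oxygens and the ester.

**9 from 7.** The four C–O bonds of the two acetals are cut. The terminal carbons of 9 are at the same oxidation level as the terminal alkyne carbons of bis-ynone 7, so two conjugate additions of the solvent alcohol per ynone, through bis-enone 8, build both acetals without a redox step.

**7 from 5 and 6.** The two C(=O)–C(sp) bonds are cut, giving the double acyl donor 5 and two equivalents of ethynyl Grignard reagent 6. The N-methoxy-N-methylamide is chosen because it stops at the ketone.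

**5 from 4.** The two amide C–N bonds are cut, back to succinyl chloride 4, whose carbonyl carbons become the two C1 atoms and whose CH2CH2 unit is the bridge of 14.

## Alternatives that were turned down

**Alternative 1:** Aryne carbomagnesiation on an acetylene bis-Grignard reagent.
- Disconnection: the C1–C(bridge) bond and the C2–Br bond of each ring; the bridge comes from acetylene and the rings from the perbrominated dimethoxyphenyl tosylate A1.
- Forward key step: halogen–magnesium exchange at the bromine between the sulfonate and a methoxy group of A1, followed by loss of the sulfonate, gives aryne A3. Both ends of the acetylene bis-Grignard reagent A2 add, and the resulting aryl magnesium species are quenched with an electrophilic bromine donor to give diarylalkyne A4. Reduction of the triple bond and ether cleavage would finish the synthesis.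
- For it: it is convergent and clearly shorter than the chosen route, and it needs no bromination of an oxygenated ring because all bromines arrive with the arene or the quench. On both points it is stronger.
- Against it:
  - A3 has a methoxy group next to one aryne carbon and a bromine next to the other. Both direct a nucleophile to the carbon remote from themselves, so the two effects oppose each other and the orientation of addition is not secured.
  - A1 has two bromines ortho to the sulfonate and a third elsewhere, so the site of exchange is a further selectivity problem.
  - A2 is poorly soluble, weakly nucleophilic, and has to add twice to two separate short-lived arynes.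
  - A4 is a diarylalkyne with four ortho bromines whose triple bond must be saturated to CH2CH2 without hydrodebromination of six C–Br bonds.
- Comparison: the chosen strategy is longer, but it fixes every substituent by connectivity, has the bridge at the sp3 level from the start, and has no organometallic or reductive step after the bromines are in place.

**Alternative 2:** Bis(thiophene dioxide) plus an ynediether.
- Disconnection: C2–C3 and C4–C5 of each ring; the two oxygenated carbons come from ynediether A6, and the other four ring carbons, three bromines and the bridge come from bis-sulfone A5.
- Forward key step: each electron-poor sulfone diene of A5 undergoes an inverse-demand Diels–Alder reaction with electron-rich A6, and cheletropic extrusion of the sulfone bridge gives arene A7. Acid then removes the tert-butyl groups.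
- For it: all six bromines, the bridge and both oxygens are placed by construction, the dienophile is symmetric so there is no orientation problem, and the endgame is one mild deprotection with no oxidant near the catechol. On the endgame it is stronger than the chosen route.
- Against it:
  - Making A5 requires oxidation at sulfur of a hexabrominated bis-thiophene, which is electron-poor and resists ordinary peracids.
  - A6 needs a multi-step synthesis and is thermally fragile, losing its tert-butyl groups as alkene on warming.
  - The cycloaddition must occur twice in transition states that pack two tert-butoxy groups between bromines.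
  - A stepwise polar addition of the very electron-rich alkyne to the electrophilic sulfone could divert material.
- Comparison: both components of this key step are specialised and must be made, whereas the chosen route starts from commercial four- and six-carbon building blocks and uses classical operations before and after the key step.

**Alternative 3:** Pyrylium ring opening and Wittig reclosure with a bis-ylide.
- Disconnection: C1–C2 and C1–C6 of each ring; C1 and the bridge come from bis-ylide A9, and the other five ring carbons from pyrylium salt A8.
- Forward key step: each ylide carbon adds to an α-carbon of A8, the 2H-pyran opens to a dienal, and an intramolecular Wittig reaction with loss of the phosphine oxide closes the benzene ring, giving bibenzyl A10.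
- For it: attack at either α-carbon of A8 leads to the same arene, so the ring-forming step has no orientation problem. On that point it is safer than the chosen key step.
- Against it:
  - A10 has no bromine and two ether-protected oxygens per ring, so all six C–Br bonds remain to be made afterwards. The third bromine of each ring must enter a deactivated dibromo-dimethoxyarene next to benzylic C–H bonds.
  - A bibenzyl of this kind is accessible in one or two steps from commercial aromatic aldehydes, so building the rings gains nothing.
  - A8 has no α-substituents, is highly electrophilic and moisture-sensitive, and its 4-methoxy group invites addition–elimination at C4 instead of attack at the α-carbon.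
- Comparison: the chosen strategy delivers 11, in which the free hydroxyl at C3 activates two of the three positions to be brominated and the carboxyl at C2 is an ipso handle, so the bromination is programmed by the ring synthesis.

Key step: step 6

Remark on the chemistry: enol ether 2 and diene 3 are written as single geometric isomers for definiteness; mixtures serve equally well because this geometry, like the stereocentres of 10, disappears on aromatisation.

## Route

Step 1
Reactants: 1 methyl 4-methoxy-3-oxobutanoate (methyl 4-methoxyacetoacetate)
Product: 2 methyl (Z)-4-methoxy-3-(trimethylsilyloxy)but-2-enoate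
Conditions: Me3SiCl, Et3N, toluene, 20 °C
Reagents that add atoms: chlorotrimethylsilane, C[Si](C)(C)Cl
Why: O-silylation of the enol form of the β-keto ester under soft enolisation gives the silyl enol ether conjugated with the ester; the C4 methyl ether is inert.

Step 2
Reactants: 2 methyl (Z)-4-methoxy-3-(trimethylsilyloxy)but-2-enoate
Product: 3 (1E,3E)-1,4-dimethoxy-1,3-bis(trimethylsilyloxy)buta-1,3-diene
Conditions: LiN(iPr)2, THF, −78 °C; Me3SiCl, −78 → 20 °C; filtered from salts under argon and used at once
Reagents that add atoms: chlorotrimethylsilane, C[Si](C)(C)Cl
Why: Kinetic γ-deprotonation of the vinylogous ester at the CH2 next to the methoxy group, then O-silylation at the ester oxygen, is the standard preparation of 1,3-bis(silyloxy)-1,3-dienes. The product is moisture-sensitive and is not stored.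

Step 3
Reactants: 4 succinyl chloride
Product: 5 N1,N4-dimethoxy-N1,N4-dimethylbutanediamide
Conditions: MeNH(OMe)·HCl (2.2 equiv), pyridine, CH2Cl2, 0 → 20 °C
Reagents that add atoms: N,O-dimethylhydroxylamine hydrochloride, CNOC.Cl
Why: N-acylation of the amine by both acid chloride groups (Weinreb amide formation). The nitrogen is fully substituted, so no cyclic imide can form.

Step 4
Reactants: 5 N1,N4-dimethoxy-N1,N4-dimethylbutanediamide; 6 ethynylmagnesium bromide
Product: 7 octa-1,7-diyne-3,6-dione
Conditions: THF, 0 → 20 °C; inverse quench into cold aq. NaHSO4; solution used directly in step 5
Reagents that add atoms: none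
Why: Weinreb ketone synthesis: chelation by the N-methoxy oxygen keeps each carbonyl carbon tetrahedral until the quench, so each takes up exactly one ethynyl group. The cold acidic inverse quench protonates the released amine before it can add to the ynone.

Step 5
Reactants: 7 octa-1,7-diyne-3,6-dione
Product: 9 1,1,8,8-tetramethoxyoctane-3,6-dione, via bis(β-methoxy enone) 8 (not isolated)
Conditions: NaOMe (0.2 equiv), MeOH, 0 → 20 °C; AcOH to neutrality
Reagents that add atoms: methanol, CO
Why: Base-catalysed double oxa-Michael addition of methanol to each terminal ynone: the first addition gives the β-methoxy enone, the second the β-ketoacetal, which is favoured in methanol. Catalytic base at low temperature keeps the 1,4-diketone from enolising into an aldol reaction, and any end left at the enone stage offers the same electrophilic carbon in step 6.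

Step 6
Reactants: 9 1,1,8,8-tetramethoxyoctane-3,6-dione; 3 (1E,3E)-1,4-dimethoxy-1,3-bis(trimethylsilyloxy)buta-1,3-diene (2.6 equiv)
Product: 11 dimethyl 6,6'-(ethane-1,2-diyl)bis(2-hydroxy-3-methoxybenzoate), via open-chain bis(silyl enol ether) 10 (not isolated)
Conditions: Me3SiOTf (0.2 equiv), CH2Cl2, −78 °C; then TiCl4 (2.2 equiv), −78 → 20 °C; aq. HCl
Reagents that add atoms: none
Why: In the first stage Me3SiOTf ionises each acetal of 9 to an oxocarbenium ion while leaving the ketones untouched, and the terminal carbon C4 of 3 adds in a vinylogous Mukaiyama aldol reaction, so both C4–C5 bonds exist in 10 before any ring closes. In the second stage TiCl4 binds each ketone and the neighbouring silyl enol ether, the ester-bearing carbon C2 attacks the ketone carbon C1 in an intramolecular Mukaiyama aldol reaction, and loss of methanol from C5 and of water from C1 aromatises the ring. The closest known reaction type is the Lewis-acid formal [3+3] cyclocondensation of 1,3-bis(silyloxy)-1,3-dienes with masked 1,3-dicarbonyl compounds such as β-ketoacetals, which gives salicylates. Each of the two rings closes in the same way, by a 6-(enolendo)-exo-trig aldol addition that forms C1–C2, followed by two eliminations. No stereocentre is kept: the centres formed at C4, C5 and C1 and the geometry of 3 all vanish on aromatisation, so nothing needs controlling. The selectivity that matters is the orientation of the two three-carbon partners, and it is secured by the order of activation: only the acetal carbon is electrophilic in the first stage, and if an oxocarbenium ion loses a proton to give the β-methoxy enone, the carbon open to conjugate attack is still C5. The C4 methoxy group sits α, not β, to the C3 carbonyl and so survives the eliminations, and the two ends of 9 are insulated by the CH2CH2 unit and react independently, hence the excess of 3 and one equivalent of TiCl4 per ring.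

Step 7
Reactants: 11 dimethyl 6,6'-(ethane-1,2-diyl)bis(2-hydroxy-3-methoxybenzoate)
Product: 12 6,6'-(ethane-1,2-diyl)bis(2-hydroxy-3-methoxybenzoic acid)
Conditions: KOH (excess), DMSO/H2O, 80 °C, argon; then aq. HCl, 0 °C
Reagents that add atoms: potassium hydroxide, [K+].[OH-]
Why: Saponification by acyl–oxygen cleavage; forcing conditions are needed because the ester is flanked by the phenoxide and the bridge CH2. The acid is liberated cold to avoid protodecarboxylation, and the aryl methyl ethers are stable to base.

Step 8
Reactants: 12 6,6'-(ethane-1,2-diyl)bis(2-hydroxy-3-methoxybenzoic acid)
Product: 13 3,3'-(ethane-1,2-diyl)bis(2,4,5-tribromo-6-methoxyphenol)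
Conditions: Br2 (excess), NaOAc, AcOH/H2O, 20 → 50 °C, dark; aq. NaHSO3
Reagents that add atoms: bromine, BrBr
Why: Electrophilic aromatic bromination: the free C3 hydroxyl activates C6 (para) and the carboxyl-bearing C2 (ortho), where ipso attack and loss of CO2 install bromine (bromodecarboxylation of a salicylic acid), and the C4 methoxy group activates the last open position, C5. All other positions are blocked, so only one hexabromide can form. Exclusion of light suppresses benzylic bromination, and the bisulfite work-up removes excess bromine and reduces any over-oxidised ring.

Step 9
Reactants: 13 3,3'-(ethane-1,2-diyl)bis(2,4,5-tribromo-6-methoxyphenol)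
Product: 14 4,4'-(ethane-1,2-diyl)bis(3,5,6-tribromobenzene-1,2-diol)
Conditions: BBr3 (6 equiv), CH2Cl2, −78 → 20 °C; H2O
Reagents that add atoms: none
Why: Lewis-acid cleavage of aryl methyl ethers: boron coordinates the ether oxygen and bromide removes the methyl group by SN2. Aryl–Br bonds and the bridge are inert, and nothing oxidising is present when the catechols are set free.

## Compound list

1 | methyl 4-methoxy-3-oxobutanoate (methyl 4-methoxyacetoacetate) | COCC(=O)CC(=O)OC | starting material
2 | methyl (Z)-4-methoxy-3-(trimethylsilyloxy)but-2-enoate | COC/C(O[Si](C)(C)C)=C/C(=O)OC | intermediate
3 | (1E,3E)-1,4-dimethoxy-1,3-bis(trimethylsilyloxy)buta-1,3-diene | CO/C=C(O[Si](C)(C)C)\C=C(/OC)O[Si](C)(C)C | intermediate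
4 | succinyl chloride (butanedioyl dichloride) | O=C(Cl)CCC(Cl)=O | starting material
5 | N1,N4-dimethoxy-N1,N4-dimethylbutanediamide | CON(C)C(=O)CCC(=O)N(C)OC | intermediate
6 | ethynylmagnesium bromide | C#C[Mg]Br | starting material
7 | octa-1,7-diyne-3,6-dione | C#CC(=O)CCC(=O)C#C | intermediate
8 | (1E,7E)-1,8-dimethoxyocta-1,7-diene-3,6-dione | CO/C=C/C(=O)CCC(=O)/C=C/OC | intermediate
9 | 1,1,8,8-tetramethoxyoctane-3,6-dione | COC(OC)CC(=O)CCC(=O)CC(OC)OC | intermediate
10 | dimethyl 4,5,12,13-tetramethoxy-7,10-dioxo-3,14-bis(trimethylsilyloxy)hexadeca-2,14-dienedioate (stereoisomer mixture) | COC(=O)C=C(O[Si](C)(C)C)C(OC)C(OC)CC(=O)CCC(=O)CC(OC)C(OC)C(O[Si](C)(C)C)=CC(=O)OC | intermediate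
11 | dimethyl 6,6'-(ethane-1,2-diyl)bis(2-hydroxy-3-methoxybenzoate) | COC(=O)c1c(O)c(OC)ccc1CCc1ccc(OC)c(O)c1C(=O)OC | intermediate
12 | 6,6'-(ethane-1,2-diyl)bis(2-hydroxy-3-methoxybenzoic acid) | OC(=O)c1c(O)c(OC)ccc1CCc1ccc(OC)c(O)c1C(=O)O | intermediate
13 | 3,3'-(ethane-1,2-diyl)bis(2,4,5-tribromo-6-methoxyphenol) | COc1c(O)c(Br)c(CCc2c(Br)c(O)c(OC)c(Br)c2Br)c(Br)c1Br | intermediate
14 | 4,4'-(ethane-1,2-diyl)bis(3,5,6-tribromobenzene-1,2-diol) | Oc1c(O)c(Br)c(CCc2c(Br)c(O)c(O)c(Br)c2Br)c(Br)c1Br | target

## Step count and least certain steps

Total step count: 9. Longest linear sequence: 7 steps (4 → 5 → 7 → 9 → 11 → 12 → 13 → 14, steps 3 to 9); the diene branch (steps 1 and 2) joins at step 6.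

**Step 6 (key step).** Three things can go wrong.
- The β-keto oxocarbenium ion may lose a proton before the diene arrives. The acid released would strip silyl groups from 3 and starve the reaction of nucleophile.
- The second ring may close incompletely, because the first salicylate ties up titanium or because the 1,4-diketone undergoes Lewis-acid cyclodehydration to a furan.
- If TiCl4 is added before the first stage is complete, the very nucleophilic diene terminus could add to a titanium-bound ketone and reverse the orientation at that end.

The fallback builds each ring on a monofunctional partner and makes the bridge bond afterwards. It sets out from 3: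
- TiCl4-mediated cyclocondensation with commercial (E)-4-methoxybut-3-en-2-one, whose β-carbon is the only site for conjugate attack, should give methyl 2-hydroxy-3-methoxy-6-methylbenzoate F1.
- Acetylation (Ac2O, pyridine) should give methyl 2-acetoxy-3-methoxy-6-methylbenzoate F2.
- Radical benzylic bromination (N-bromosuccinimide, azobisisobutyronitrile, PhCF3, reflux) should give methyl 2-acetoxy-6-(bromomethyl)-3-methoxybenzoate F3.
- Wurtz-type reductive homocoupling with SmI2 in THF should give dimethyl 6,6'-(ethane-1,2-diyl)bis(2-acetoxy-3-methoxybenzoate) F4.
- Methanolysis of the acetates (K2CO3, MeOH) brings the sequence back to the route at 11.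

**Step 8.** The ipso-substitution at C2 may lag behind the ordinary substitutions, bromination at C5 may stall once the ring carries two bromines, or excess bromine may oxidise the guaiacol ring or attack the benzylic CH2 by a radical chain. The fallback separates decarboxylation from bromination. It sets out from 12: thermal protodecarboxylation (Cu2O cat., quinoline, 180 °C) should give 5,5'-(ethane-1,2-diyl)bis(2-methoxyphenol) F5. Three ordinary electrophilic brominations per ring (Br2, FeBr3 cat., CH2Cl2, dark) then return to the route at 13.

**Step 4.** The released amine or excess acetylide may add to the bis-ynone during the quench, and the terminal bis-ynone may polymerise on concentration. The fallback avoids both the amide and the free terminal ynone. It sets out from 4: Friedel–Crafts acylation of bis(trimethylsilyl)acetylene (AlCl3, CH2Cl2, 0 °C) should give the storable 1,8-bis(trimethylsilyl)octa-1,7-diyne-3,6-dione F6. NaOMe in MeOH then removes the silyl groups and adds methanol in the same flask, returning to the route at 9.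

**Step 5.** Methoxide may trigger an intramolecular aldol condensation of the 1,4-diketone, or addition may stop at a mixed enone/acetal stage. The fallback avoids alkoxide base. It sets out from 7: conjugate addition of diethylamine (CH2Cl2, 0 °C) should give (1E,7E)-1,8-bis(diethylamino)octa-1,7-diene-3,6-dione F7. Exchange of the amine for methanol under acid (HCl in dry MeOH, 20 °C) returns to the route at 9.

**Step 7.** Acyl substitution at an ester flanked by a phenoxide and the bridge CH2 may be slow and leave mono-ester, and the acid may decarboxylate if liberated warm. The fallback cleaves the alkyl–oxygen bond instead. It sets out from 11: SN2 attack of iodide on the ester methyl groups (LiI, pyridine, reflux; then cold aq. HCl) returns to the route at 12 without a new compound.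

## Further compounds

F1 | step 6 | methyl 2-hydroxy-3-methoxy-6-methylbenzoate | COC(=O)c1c(C)ccc(OC)c1O
F2 | step 6 | methyl 2-acetoxy-3-methoxy-6-methylbenzoate | COC(=O)c1c(C)ccc(OC)c1OC(C)=O
F3 | step 6 | methyl 2-acetoxy-6-(bromomethyl)-3-methoxybenzoate | COC(=O)c1c(CBr)ccc(OC)c1OC(C)=O
F4 | step 6 | dimethyl 6,6'-(ethane-1,2-diyl)bis(2-acetoxy-3-methoxybenzoate) | COC(=O)c1c(OC(C)=O)c(OC)ccc1CCc1ccc(OC)c(OC(C)=O)c1C(=O)OC
F5 | step 8 | 5,5'-(ethane-1,2-diyl)bis(2-methoxyphenol) | COc1ccc(CCc2ccc(OC)c(O)c2)cc1O
F6 | step 4 | 1,8-bis(trimethylsilyl)octa-1,7-diyne-3,6-dione | C[Si](C)(C)C#CC(=O)CCC(=O)C#C[Si](C)(C)C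
F7 | step 5 | (1E,7E)-1,8-bis(diethylamino)octa-1,7-diene-3,6-dione | CCN(CC)/C=C/C(=O)CCC(=O)/C=C/N(CC)CC
F0 | step 7 | none | none
A1 | alternative 1 | 2,3,6-tribromo-4,5-dimethoxyphenyl 4-methylbenzenesulfonate | COc1c(OC)c(Br)c(OS(=O)(=O)c2ccc(C)cc2)c(Br)c1Br
A2 | alternative 1 | ethyne-1,2-diylbis(magnesium bromide) | Br[Mg]C#C[Mg]Br
A3 | alternative 1 | 3,4-dibromo-5,6-dimethoxybenzyne | COC1=C(OC)C(Br)=C(Br)C#C1
A4 | alternative 1 | 1,2-bis(2,3,6-tribromo-4,5-dimethoxyphenyl)ethyne | COc1c(OC)c(Br)c(C#Cc2c(Br)c(OC)c(OC)c(Br)c2Br)c(Br)c1Br
A5 | alternative 2 | 3,3'-(ethane-1,2-diyl)bis(2,4,5-tribromothiophene 1,1-dioxide) | O=S1(=O)C(Br)=C(CCC2=C(Br)S(=O)(=O)C(Br)=C2Br)C(Br)=C1Br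
A6 | alternative 2 | 1,2-di-tert-butoxyethyne | CC(C)(C)OC#COC(C)(C)C
A7 | alternative 2 | 1,2-bis(2,3,6-tribromo-4,5-di-tert-butoxyphenyl)ethane | CC(C)(C)Oc1c(OC(C)(C)C)c(Br)c(CCc2c(Br)c(OC(C)(C)C)c(OC(C)(C)C)c(Br)c2Br)c(Br)c1Br
A8 | alternative 3 | 3,4-dimethoxypyrylium tetrafluoroborate | COc1c[o+]ccc1OC.F[B-](F)(F)F
A9 | alternative 3 | butane-1,4-diylidenebis(triphenylphosphorane) | C(CC=P(c1ccccc1)(c1ccccc1)c1ccccc1)C=P(c1ccccc1)(c1ccccc1)c1ccccc1
A10 | alternative 3 | 1,2-bis(3,4-dimethoxyphenyl)ethane | COc1ccc(CCc2ccc(OC)c(OC)c2)cc1OC
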